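A closed, stirred vessel takes solid substrate into solution, and reagent meets it there to give target.

| flask | solid substrate | reagent | remark | time |
|---|---|---|---|---|
| zeta | 0.010 M | 0.75 equiv | run made earlier |  |
| delta | 0.010 M | 1.1 equiv | run made earlier |  |
| alpha | 0.0050 M | 1.5 equiv | run made earlier |  |
| flask | 0.010 M | 1.50 equiv |  | 8.0 h |

| run | time / h | target / % | dissolved substrate / % | solid substrate / % |
|---|---|---|---|---|
| zeta | 0.833 | 2.3 | 3.1 | 94.2 |
| zeta | 2.50 | 11.2 | 5.0 | 83.1 |
| zeta | 4.00 | 19.6 | 6.4 | 73.1 |
| zeta | 6.00 | 29.2 | 8.3 | 63.3 |
| delta | 0.833 | 3.5 | 2.4 | 94.0 |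
| delta | 2.50 | 14.6 | 4.0 | 83.5 |
| delta | 4.00 | 23.8 | 5.0 | 72.6 |
| delta | 6.00 | 33.9 | 5.5 | 59.7 |
| alpha | 1.50 | 12.8 | 8.2 | 79.5 |
| alpha | 3.00 | 29.9 | 9.9 | 59.8 |
| alpha | 5.00 | 48.9 | 13.9 | 36.7 |
| alpha | 6.00 | 56.7 | 17.0 | 26.1 |

(scatter of a reading: 0.5 percentage points)

- solid, in amounts per volume of the solution: solid substrate
- at the start none of the solid substrate is in solution
- dissolved substrate means what is dissolved; the solid is not counted in it

- concentration of target at 8.0 h, in M
- concentration of dissolved substrate at 8.0 h, in M
- concentration of reagent at 8.0 h, in M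

No reading shows reagent, so c(reagent) has to be inferred from the target rate. Target gained per hour, divided by c(dissolved substrate), is a pseudo-first-order constant that follows c(reagent). In the delta run it reads 2.08 h⁻¹ over the first two readings and 0.962 h⁻¹ over the last two. That is a fall by a factor 2.16. Charge minus target falls by a factor of just 1.24. This reckoning takes the excess as a first-order loss of reagent, the drain constant 0.166 h⁻¹, a rough reading.

The ladder follows. Dissolved substrate has a half-life of 0.333 h early in the delta run, shorter than the reagent's 4.18 h, so it tracks its supply. This reckoned reagent half-life is shorter than the flask's 8.0 h, so the drain is expected to act within the flask's time. At the delta run's mean loss the solid lasts 14.9 h, longer than 8.0 h, so solid is expected to remain in the flask. Target is taken to form at the delta run's 5.65 × 10⁻⁴ M h⁻¹. In the flask the charge 0.0150 M shrinks by the factor 0.265, and target formation removes a further 0.00250 M, leaving c(reagent) near 0.00147 M.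

The forecast gives c(target) 0.0049 M, c(dissolved substrate) 6.200 × 10⁻⁴ M and c(reagent) 0.0101 M, on the ground “one reagent per target”. Its reagent stands above this reckoning.

The flask gives c(target) 0.00472 M, c(dissolved substrate) 6.18 × 10⁻⁴ M and c(reagent) 0.00298 M.

    solid substrate ⇌ dissolved substrate, rate k1*(cs1 - [dissolved substrate]) while solid is left; crystals form when [dissolved substrate] > cs1 (solubility = 2.40 mM, k = 0.00540 min⁻¹)
    dissolved substrate + reagent → target (k = 4.30 M⁻¹ min⁻¹)
    reagent → side product (k = 0.00190 min⁻¹)

The forecast holds for target and dissolved substrate, but its reagent is 3.39 times the flask's. The flask's reagent is twice the reckoned value, and the flask holds side product at 0.00731 M. The neighbouring flask, charged with 2.50 equiv of reagent, reached target 0.00533 M. The same factor and the same reckoning give it c(reagent) 0.00368 M. That neighbouring flask holds 0.00657 M, more than reckoned. Its side product stands at 0.0131 M, more than its target.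

The runs were computed with constants of no real substance; noise was put on by code.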